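**Retrosynthetic overview**

- Everything traces back to two bought aromatics: 3,4,5-trimethoxyphenol (1, ring A) and (E)-ferulic acid (2, ring B plus the three-carbon bridge). No protecting groups are used.
- Second disconnection (first bond made): the ring A–carbonyl bond. Forward, this is a chalcone-synthase-like C-acylation of the phloroglucinol-type ring by the intact feruloyl unit, giving, by way of the boron chelate 3, the 2'-hydroxychalcone 4.
- First disconnection (last bond made): the O1–C2 bond of the target 5, opened by a retro-oxa-Michael to chalcone 4. Forward, this is the chalcone isomerase step, run with a chiral bifunctional catalyst that sets C2 as (S) as the ring closes.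
- Ring order: rings A and B are bought; ring C (the pyranone) is the only ring formed, and it is formed last.

The sense of induction of the thiourea of step 2 is not assigned in advance, but is read on a first small run (chiral HPLC against racemate; circular dichroism of a (2S)-flavanone is positive near 330 nm and negative near 290 nm). That run decides whether the quinine- or the quinidine-derived pseudoenantiomer (same formula, C29H28F6N4OS) is used, with nothing else changed.

**Route**

Step 1
Reactants: 1 3,4,5-trimethoxyphenol (1.3 equiv); 2 (E)-ferulic acid (1.0 equiv)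
Product: 4 (E)-1-(2-hydroxy-4,5,6-trimethoxyphenyl)-3-(4-hydroxy-3-methoxyphenyl)prop-2-en-1-one, via difluoroboron chelate 3 (not isolated)
Conditions: BF3·OEt2 (neat, 8 equiv), 85 °C, 2 h, N2; then ice–H2O/THF, rt, 1 h
Reagents that add atoms: none
Why: A Nencki-type Friedel–Crafts C-acylation in which BF3 turns the carboxylic acid into the acyl donor; the two free positions of 1 are identical by symmetry and both ortho to the hydroxyl, so only one ketone can form, and the product is held as the boron chelate 3, whose phenol oxygen is tied up and cannot add to the enone, so the chalcone stays open with its (E)-alkene intact and no stereocentre is created.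

Step 2
Reactants: 4 (E)-1-(2-hydroxy-4,5,6-trimethoxyphenyl)-3-(4-hydroxy-3-methoxyphenyl)prop-2-en-1-one
Product: 5 agecorynin E, (2S)-2-(4-hydroxy-3-methoxyphenyl)-5,6,7-trimethoxy-2,3-dihydro-4H-chromen-4-one
Conditions: N-[3,5-bis(trifluoromethyl)phenyl]thiourea of 9-amino-9-deoxy-epi-quinine or -epi-quinidine (15 mol%, whichever pseudoenantiomer delivers the (2S) flavanone), PhCl, 20 °C, 72 h, dark; SiO2 plug; recrystallise (EtOAc–heptane)
Reagents that add atoms: none
Why: A bifunctional amine–thiourea catalysed intramolecular oxa-Michael addition (6-endo-trig, the chalcone isomerase reaction) in which the thiourea hydrogen-bonds the carbonyl oxygen while the quinuclidine nitrogen takes up the 2'-OH proton, so the phenoxide adds inside a chiral ion pair to one face of the enone and sets C2 as (S) under catalyst control, while the 6'-methoxy group twists the enone out of conjugation and makes ring closure strongly downhill so the kinetic ee is not washed out by the back reaction.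

**Compound list**

1 | 3,4,5-trimethoxyphenol | COc1cc(O)cc(OC)c1OC | starting material
2 | (E)-ferulic acid, (2E)-3-(4-hydroxy-3-methoxyphenyl)prop-2-enoic acid | COc1cc(/C=C/C(=O)O)ccc1O | starting material
3 | difluoroboron chelate of chalcone 4 (BF2 bridging the 2'-phenolate oxygen and the carbonyl oxygen; forms in the flask in step 1, not isolated) | COc1cc(/C=C/C2=[O+][B-](F)(F)Oc3cc(OC)c(OC)c(OC)c23)ccc1O | intermediate
4 | (E)-1-(2-hydroxy-4,5,6-trimethoxyphenyl)-3-(4-hydroxy-3-methoxyphenyl)prop-2-en-1-one (2'-hydroxychalcone) | COc1cc(/C=C/C(=O)c2c(O)cc(OC)c(OC)c2OC)ccc1O | intermediate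
5 | agecorynin E, (2S)-2-(4-hydroxy-3-methoxyphenyl)-5,6,7-trimethoxy-2,3-dihydro-4H-chromen-4-one | COc1cc([C@@H]2CC(=O)c3c(cc(OC)c(OC)c3OC)O2)ccc1O | target

**Step count and risks**

Total step count: 2. Longest linear sequence: 2.

The route has only two steps, so both are ranked. Step 2 is ranked twice because it can fail in two unrelated ways, each with its own fallback.

Risk 1, step 2 (conversion and ee with the free para-phenol). The 4-OH of ring B is the most acidic site of chalcone 4. It can bind the catalyst amine unproductively, its phenoxide makes the enone a poor acceptor, and in the product it offers a quinone-methide path for ring opening. The fallback sets out from 4 and comes back at 5. The unchelated 4-OH is silylated selectively (TBSCl, imidazole, DMF, 0 °C; the 2'-OH is locked in its hydrogen bond to the carbonyl and reacts far more slowly) to give the silyl ether (E)-1-(2-hydroxy-4,5,6-trimethoxyphenyl)-3-[4-(tert-butyldimethylsilyloxy)-3-methoxyphenyl]prop-2-en-1-one F1. The same thiourea-catalysed ring closure (catalyst C29H28F6N4OS as the pseudoenantiomer chosen for 2S, PhCl, 20 °C) then gives the silylated flavanone (2S)-2-[4-(tert-butyldimethylsilyloxy)-3-methoxyphenyl]-5,6,7-trimethoxy-2,3-dihydro-4H-chromen-4-one F2. HF·pyridine in THF at 0 °C removes the silyl group under acidic conditions, which do not open the ring, and gives 5. This costs two extra steps.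

Risk 2, step 1 (C-acylation against other channels). Ferulic acid can instead add through its β-carbon to the electron-rich ring (4-aryl-dihydrocoumarin), or esterify its own phenol; a yield of 40–55% is the realistic expectation. The fallback sets out from 1 and comes back at 4. Phenol 1 is C-acetylated with AcOH in BF3·OEt2 at 90 °C, a reaction with no conjugate-addition channel. Water work-up hydrolyses the acetophenone difluoroboron chelate F3 to 1-(2-hydroxy-4,5,6-trimethoxyphenyl)ethan-1-one F4. Claisen–Schmidt condensation of F4 with vanillin (COc1cc(C=O)ccc1O; KOH, EtOH–H2O, rt, then cold dilute HCl) builds the Cα=Cβ bond instead of the aryl–carbonyl bond and delivers 4. In strong base the chalcone is a dianion and does not cyclise, and cold acidification returns 4 before ring closure starts.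

Risk 3, step 2 (eroded configuration). The ring closure is reversible in principle, so long reaction times, a basic work-up or warm silica can lower the ee, and crystallisation may not upgrade it. The fallback sets out from 4 and comes back at 5. Ring closure without chirality (NaOAc, EtOH, reflux) gives the racemic flavanone (2RS)-2-(4-hydroxy-3-methoxyphenyl)-5,6,7-trimethoxy-2,3-dihydro-4H-chromen-4-one F5. Preparative chiral SFC on an amylose tris(3,5-dimethylphenylcarbamate) phase (CO2–MeOH, neutral) resolves it into 5 and its mirror image, (2R)-2-(4-hydroxy-3-methoxyphenyl)-5,6,7-trimethoxy-2,3-dihydro-4H-chromen-4-one F6. F6 is racemised under the same NaOAc/EtOH conditions (retro-oxa-Michael and re-closure) and fed back as F5.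

**Further compounds**

F1 | step 2 | (E)-1-(2-hydroxy-4,5,6-trimethoxyphenyl)-3-[4-(tert-butyldimethylsilyloxy)-3-methoxyphenyl]prop-2-en-1-one | COc1cc(/C=C/C(=O)c2c(O)cc(OC)c(OC)c2OC)ccc1O[Si](C)(C)C(C)(C)C
F2 | step 2 | (2S)-2-[4-(tert-butyldimethylsilyloxy)-3-methoxyphenyl]-5,6,7-trimethoxy-2,3-dihydro-4H-chromen-4-one | COc1cc([C@@H]2CC(=O)c3c(cc(OC)c(OC)c3OC)O2)ccc1O[Si](C)(C)C(C)(C)C
F3 | step 1 | difluoroboron chelate of 1-(2-hydroxy-4,5,6-trimethoxyphenyl)ethan-1-one | CC1=[O+][B-](F)(F)Oc2cc(OC)c(OC)c(OC)c12
F4 | step 1 | 1-(2-hydroxy-4,5,6-trimethoxyphenyl)ethan-1-one | CC(=O)c1c(O)cc(OC)c(OC)c1OC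
F5 | step 2 | (2RS)-2-(4-hydroxy-3-methoxyphenyl)-5,6,7-trimethoxy-2,3-dihydro-4H-chromen-4-one (racemate) | COc1cc(C2CC(=O)c3c(cc(OC)c(OC)c3OC)O2)ccc1O
F6 | step 2 | (2R)-2-(4-hydroxy-3-methoxyphenyl)-5,6,7-trimethoxy-2,3-dihydro-4H-chromen-4-one | COc1cc([C@H]2CC(=O)c3c(cc(OC)c(OC)c3OC)O2)ccc1O
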